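I decided to read J against D and to leave the clock out.

common to all: E 160 mM (held)

| flask | D | remark | time |
|---|---|---|---|
| Tuesday's | 0.67 M | the very flask that is asked about, followed so far |  |
| Monday's | 1.3 M | run made earlier |  |
| flask | 0.67 M |  | 8.0 d |

| run | time / d | J / % | D / % |
|---|---|---|---|
| Tuesday's | 0.417 | 26 | 67 |
| Tuesday's | 0.625 | 44 | 56 |
| Tuesday's | 1.04 | 66 | 30 |
| Tuesday's | 2.08 | 62 | 2 |
| Tuesday's | 3.00 | 38 | 0 |
| Monday's | 0.417 | 20 | 83 |
| Monday's | 0.833 | 35 | 66 |
| Monday's | 1.67 | 57 | 35 |
| Monday's | 4.00 | 50 | 0 |
| Monday's | 8.00 | 3 | 0 |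

(scatter of a reading: 2 percentage points)

* time up to 8.0 d at which J stands highest
* the amount of J, in percent of the D charged, at that time
* the first time at which J reaches 49 %, in the same percent, in d

- the numbers in the tables scatter by 2 percentage points (one standard deviation)
- at the start none of E is in solution

I assumed that D and J are consumed by the same dissolved E, each in proportion to its own amount. Dissolved E then cancels from the ratio of the two rates, and J as a fraction of the charge becomes a curve in D, also as a fraction: D to the power s, less D, divided by one less s. On that assumption the held level of E moves the clock and leaves the curve alone. The limit of 8.0 d lay past the peak, since Tuesday's J was already falling at 3.00 d. The charge moves the clock too: Monday's flask, with twice the D, took 1.67 d to reach D 35 %, and Tuesday's took 1.04 d to reach 30 %.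

So s has to be known well, and the reading I took for it, with a scatter of 2 percentage points on each of its numbers, is Tuesday's J 62 % at D 2 %. Solved there, the curve gave me the selectivity factor s, the fractional rate of loss of J over that of D, as 0.155. At Monday's D 35 % it gives J 59.2 %, and the reading was 57 %. The peak lies where D equals s times J. I reckoned J 71.0 % at D 11.0 %, near 1.42 d by interpolating ln D between Tuesday's readings. Doubling s gives a peak of 59.1 %, and halving it gives 80.7 %.

The forecast gave 75 % at 1.4 d, with J reaching 49 % at 0.75 d, holding that “J is barely consumed until D runs low”. My peak lay lower than its figure.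

The flask stood highest at 70.2 % at 1.51 d and first reached 49 % at 0.731 d.

    E ⇌ L, rate k1*(csat - [L]) (kL = 0.00290 min⁻¹)
    D + L → J (k = 0.0270 L mol⁻¹ min⁻¹)
    L + J → G (k = 0.00130 L mol⁻¹ min⁻¹)
    L → Z (k = 3.50 × 10⁻⁶ min⁻¹)
    L + J → Q (k = 0.00310 L mol⁻¹ min⁻¹)

The best stop in this flask came with D still at 11.4 %, and s times the best J gives 10.9 %. For a flask charged with 0.27 M of D, E held alike, s gives the same 71.0 % of that charge; that flask stood highest at 70.2 %.

(All runs were computed with made-up constants.)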